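**Retrosynthetic overview**

1. Target 28 (azulene locants C1–C8a; side chain C1'–C7', C2' bonded to C5) comes from triol 27 by hindrance-controlled diacetylation; ring B (seven-membered, C3a–C4–C5–C6–C7–C8–C8a) comes from intramolecular Ni/Cr coupling C7–C8 of the aldehyde/2-iodoalkene 25.
2. 25 comes from diol 21, which is cut at C2'–C3' and at C4–C5 into four components joined in one pot by diboration and double allylboration: (3Z)-penta-1,3-diene 16 (C7, C6, C5, C2', C1'), B2pin2 17, 4-methylpent-3-enal 15 (C3'–C7') and the ring A aldehyde 13 (C4, ring A, C8).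
3. Enabling feature: the adjacent methines C5 (ring B) and C2' (chain) each carry an oxygenated carbon (C4–OH in ring B, C3'–OAc in the chain). This 1,4-diol with two stereocentres between is the retron of a diene 1,2-bis(boronate) reacting twice with aldehydes; ring B atoms C6 (CH2) and C7 (CH–O) are the vinyl group this leaves on C5.
4. 13 comes from cyclopent-2-en-1-one 1 by enantioselective conjugate addition of a 1-silylvinyl group (C8a, C8), hydroxymethylation (C3a, C4), enol triflate methylation (C3 methyl, C2=C3) and iododesilylation.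
5. Ring order: ring A is present from 1; ring B is closed in the last C–C bond formation (step 14).

Key step: step 10

Remark on the chemistry: where the sense of induction of a chiral ligand or catalyst rests on analogy, the enantiomer that delivers the stated configuration is meant.

**Route**

Step 1
Reactants: 1 cyclopent-2-en-1-one; 2 ethynyl(trimethyl)silane
Product: 5 trimethyl({(3R)-3-[1-(trimethylsilyl)ethenyl]cyclopent-1-en-1-yl}oxy)silane, via vinylalane 3 (not isolated), via aluminium enolate 4 (not isolated)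
Conditions: 2, i-Bu2AlH, hexanes/THF, 55 °C; then 1, CuCl2·2H2O (5 mol%), chiral sulfonate-bearing imidazolinium salt (NHC precursor, 5 mol%; enantiomer giving 3R), THF, −78 °C; then Me3SiOTf, −78 to 0 °C
Reagents that add atoms: trimethylsilyl trifluoromethanesulfonate, C[Si](C)(C)OS(=O)(=O)C(F)(F)F
Why: Copper-catalysed enantioselective conjugate addition of a silyl-substituted vinylaluminium (from hydroalumination of 2) to a cyclic enone should set C8a (R) under ligand control, and O-silylation of the aluminium enolate fixes the enolate position at the future C3a.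

Step 2
Reactants: 5 trimethyl({(3R)-3-[1-(trimethylsilyl)ethenyl]cyclopent-1-en-1-yl}oxy)silane
Product: 6 (2R,3R)-2-(hydroxymethyl)-3-[1-(trimethylsilyl)ethenyl]cyclopentan-1-one
Conditions: aq. CH2O (37%), Sc(OTf)3 (5 mol%), THF, rt
Reagents that add atoms: formaldehyde, C=O
Why: Mukaiyama aldol hydroxymethylation at the regiodefined enol ether carbon should place the CH2OH group anti to the neighbouring silylvinyl group, giving the trans-2,3 pattern (future C3a), which is also the thermodynamic one.

Step 3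
Reactants: 6 (2R,3R)-2-(hydroxymethyl)-3-[1-(trimethylsilyl)ethenyl]cyclopentan-1-one
Product: 7 (2R,3R)-2-({[tert-butyl(dimethyl)silyl]oxy}methyl)-3-[1-(trimethylsilyl)ethenyl]cyclopentan-1-one
Conditions: TBSCl, imidazole, DMF, 0 °C to rt
Reagents that add atoms: tert-butyl(chloro)dimethylsilane, CC(C)(C)[Si](C)(C)Cl
Why: Standard silylation of the primary alcohol blocks retro-aldol and dehydration of the β-hydroxy ketone without touching the stereocentres.

Step 4
Reactants: 7 (2R,3R)-2-({[tert-butyl(dimethyl)silyl]oxy}methyl)-3-[1-(trimethylsilyl)ethenyl]cyclopentan-1-one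
Product: 9 (4R,5R)-5-({[tert-butyl(dimethyl)silyl]oxy}methyl)-4-[1-(trimethylsilyl)ethenyl]cyclopent-1-en-1-yl trifluoromethanesulfonate, via lithium enolate 8 (not isolated)
Conditions: LiN(i-Pr)2, THF, −78 °C; then PhNTf2, −78 to 0 °C
Reagents that add atoms: N-phenylbis(trifluoromethanesulfonimide), O=S(=O)(N(c1ccccc1)S(=O)(=O)C(F)(F)F)C(F)(F)F
Why: Kinetic deprotonation at the unhindered C5 methylene (not at the branched C2 methine) followed by O-triflation of the enolate should give the less substituted enol triflate with both stereocentres untouched.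

Step 5
Reactants: 9 (4R,5R)-5-({[tert-butyl(dimethyl)silyl]oxy}methyl)-4-[1-(trimethylsilyl)ethenyl]cyclopent-1-en-1-yl trifluoromethanesulfonate
Product: 10 tert-butyl(dimethyl)({(1S,5R)-2-methyl-5-[1-(trimethylsilyl)ethenyl]cyclopent-2-en-1-yl}methoxy)silane
Conditions: MeMgBr, Fe(acac)3 (5 mol%), THF/NMP, −30 to 0 °C
Reagents that add atoms: methylmagnesium bromide, C[Mg]Br
Why: Iron-catalysed cross-coupling of an alkenyl triflate with a methyl Grignard reagent installs the C3 methyl on the C2=C3 alkene; the alkenylsilane and the silyl ether are inert.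

Step 6
Reactants: 10 tert-butyl(dimethyl)({(1S,5R)-2-methyl-5-[1-(trimethylsilyl)ethenyl]cyclopent-2-en-1-yl}methoxy)silane
Product: 11 tert-butyl({(1S,5R)-5-(1-iodoethenyl)-2-methylcyclopent-2-en-1-yl}methoxy)dimethylsilane
Conditions: NIS, MeCN, 0 °C, dark
Reagents that add atoms: N-iodosuccinimide, O=C1CCC(=O)N1I
Why: Ipso-iododesilylation of the 1-silylalkene should give the 2-iodoalkene needed for ring closure, since the ring alkene can only form a reversible iodonium ion in this medium while loss of silicon is irreversible.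

Step 7
Reactants: 11 tert-butyl({(1S,5R)-5-(1-iodoethenyl)-2-methylcyclopent-2-en-1-yl}methoxy)dimethylsilane
Product: 12 [(1S,5R)-5-(1-iodoethenyl)-2-methylcyclopent-2-en-1-yl]methanol
Conditions: HF·pyridine, THF/pyridine, 0 °C
Reagents that add atoms: none
Why: Fluoride-mediated cleavage of the primary silyl ether under buffered conditions that do not eliminate HI from the iodoalkene.

Step 8
Reactants: 12 [(1S,5R)-5-(1-iodoethenyl)-2-methylcyclopent-2-en-1-yl]methanol
Product: 13 (1S,5R)-5-(1-iodoethenyl)-2-methylcyclopent-2-ene-1-carbaldehyde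
Conditions: Dess–Martin periodinane, NaHCO3, CH2Cl2, 0 °C; used at once
Reagents that add atoms: none
Why: Buffered periodinane oxidation is neutral enough to avoid epimerisation at C3a and migration of the β,γ-alkene into conjugation.

Step 9
Reactants: 14 4-methylpent-3-en-1-ol
Product: 15 4-methylpent-3-enal
Conditions: Dess–Martin periodinane, NaHCO3, CH2Cl2, 0 °C; used as a solution at once
Reagents that add atoms: none
Why: The same buffered periodinane oxidation gives the β,γ-unsaturated aldehyde without isomerisation.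

Step 10
Reactants: 16 (3Z)-penta-1,3-diene; 17 bis(pinacolato)diboron; 15 4-methylpent-3-enal; 13 (1S,5R)-5-(1-iodoethenyl)-2-methylcyclopent-2-ene-1-carbaldehyde
Product: 21 (1R,2S,3S,4S)-2-ethenyl-1-[(1S,5R)-5-(1-iodoethenyl)-2-methylcyclopent-2-en-1-yl]-3,7-dimethyloct-6-ene-1,4-diol, via bis(boronate) 18 (not isolated), via allylboronate 19 (not isolated), via bis(borate) 20 (not isolated)
Conditions: 16 (1.3 equiv), 17 (1.0 equiv), Pt(dba)3 (3 mol%), TADDOL-derived aryl phosphonite (6 mol%; enantiomer giving (2S)-18), toluene, 60 °C, sealed; then 15 (1.0 equiv), rt to 40 °C; then 13 (0.75 equiv), (R)-TRIP (10 mol%), 4 Å MS, −30 °C to rt; aq. NaHCO3 work-up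
Reagents that add atoms: none
Why: Platinum-catalysed enantioselective 1,2-diboration of the terminal alkene of the cis-diene (which cannot reach the s-cis geometry needed for 1,4-addition) gives the α-chiral allylic bis(boronate) 18; its secondary allylic C–B unit adds to 15 through a closed chair transition state, forming the C2'–C3' bond and unmasking the primary (E)-allylboronate 19, which adds to 13 through a second chair under chiral phosphoric acid catalysis to form C4–C5 (closest known reaction types: tandem diene diboration/double allylboration of dicarbonyl compounds, and phosphoric-acid-catalysed allylboration with γ-substituted allyl pinacolboronates). No ring is closed; four components are joined, and both rings come from outside this step (ring A from 13, ring B from step 14). C2' and C3' are set by chirality transfer from the C–B stereocentre of 18: the (Z)-methyl is axial in the chair, which forces the CH2Bpin group equatorial, so one diastereoface reacts, the methyl and the new oxygen come out syn, and the new alkene is E. C5 and C4 are set in the second chair: the E geometry puts the C2' branch equatorial and gives the anti relation (cis on the later ring) of the C4 oxygen and the C5 side chain, while the absolute sense is fixed by (R)-TRIP directing the allyl group to the Re face of 13, reinforced by the C2' centre of 19 (its hydrogen toward the aldehyde substituent to avoid a syn-pentane contact, the C3' chain anti). The step needs chemoselectivity in the order of the two additions, secured because only the secondary boronate of 18 is allylic while 15 is present (the primary C–B unit becomes allylic only after the first addition and is sluggish without acid) and because 13 and the acid are added after 15 is consumed. The β,γ-unsaturated aldehydes should survive because the medium is aprotic and neutral to weakly acidic.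

Step 11
Reactants: 21 (1R,2S,3S,4S)-2-ethenyl-1-[(1S,5R)-5-(1-iodoethenyl)-2-methylcyclopent-2-en-1-yl]-3,7-dimethyloct-6-ene-1,4-diol
Product: 22 1,4-bis(triethylsilyl) ether of 21
Conditions: Et3SiOTf, 2,6-lutidine, CH2Cl2, −78 to 0 °C
Reagents that add atoms: triethylsilyl trifluoromethanesulfonate, CC[Si](CC)(CC)OS(=O)(=O)C(F)(F)F
Why: Silylation with the reactive silyl triflate covers both secondary alcohols, including the hindered C4–OH, so that the later aldehyde cannot form lactols.

Step 12
Reactants: 22 1,4-bis(triethylsilyl) ether of 21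
Product: 24 (3S,4S,5S)-3-{(R)-[(1S,5R)-5-(1-iodoethenyl)-2-methylcyclopent-2-en-1-yl][(triethylsilyl)oxy]methyl}-4,8-dimethyl-5-[(triethylsilyl)oxy]non-7-en-1-ol, via B-alkyl-9-BBN 23 (not isolated)
Conditions: 9-BBN, THF, 0 °C to rt; then NaOH, H2O2, 0 °C
Reagents that add atoms: hydrogen peroxide, OO
Why: Hydroboration–oxidation with 9-BBN is selective for the monosubstituted vinyl group over the trisubstituted alkenes and the deactivated 2-iodoalkene, and places the hydroxyl on the terminal carbon (future C7).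

Step 13
Reactants: 24 (3S,4S,5S)-3-{(R)-[(1S,5R)-5-(1-iodoethenyl)-2-methylcyclopent-2-en-1-yl][(triethylsilyl)oxy]methyl}-4,8-dimethyl-5-[(triethylsilyl)oxy]non-7-en-1-ol
Product: 25 (3S,4S,5S)-3-{(R)-[(1S,5R)-5-(1-iodoethenyl)-2-methylcyclopent-2-en-1-yl][(triethylsilyl)oxy]methyl}-4,8-dimethyl-5-[(triethylsilyl)oxy]non-7-enal
Conditions: Dess–Martin periodinane, NaHCO3, CH2Cl2, 0 °C
Reagents that add atoms: none
Why: Buffered periodinane oxidation of the primary alcohol leaves silyl ethers, alkenes and the iodoalkene untouched.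

Step 14
Reactants: 25 (3S,4S,5S)-3-{(R)-[(1S,5R)-5-(1-iodoethenyl)-2-methylcyclopent-2-en-1-yl][(triethylsilyl)oxy]methyl}-4,8-dimethyl-5-[(triethylsilyl)oxy]non-7-enal
Product: 26 (3aS,4R,5S,7R,8aR)-3-methyl-8-methylidene-5-{(2S,3S)-6-methyl-3-[(triethylsilyl)oxy]hept-5-en-2-yl}-4-[(triethylsilyl)oxy]-1,3a,4,5,6,7,8,8a-octahydroazulen-7-ol
Conditions: CrCl2 (excess), NiCl2 (cat.), chiral oxazoline–sulfonamide ligand (enantiomer giving 7R), Et3N, THF, rt, 3 mM, slow addition of 25
Reagents that add atoms: none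
Why: Intramolecular Nozaki–Hiyama–Kishi reaction, in which the alkenylchromium formed from the 2-iodoalkene adds to the aldehyde, should close ring B at C7–C8 and create the exocyclic methylene, with the chiral ligand on chromium setting C7 (R).

Step 15
Reactants: 26 (3aS,4R,5S,7R,8aR)-3-methyl-8-methylidene-5-{(2S,3S)-6-methyl-3-[(triethylsilyl)oxy]hept-5-en-2-yl}-4-[(triethylsilyl)oxy]-1,3a,4,5,6,7,8,8a-octahydroazulen-7-ol
Product: 27 (3aS,4R,5S,7R,8aR)-5-[(2S,3S)-3-hydroxy-6-methylhept-5-en-2-yl]-3-methyl-8-methylidene-1,3a,4,5,6,7,8,8a-octahydroazulene-4,7-diol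
Conditions: HF·pyridine, THF/pyridine, 0 °C to rt
Reagents that add atoms: none
Why: Fluoride-mediated desilylation removes both triethylsilyl ethers without affecting the allylic alcohol or the alkenes.

Step 16
Reactants: 27 (3aS,4R,5S,7R,8aR)-5-[(2S,3S)-3-hydroxy-6-methylhept-5-en-2-yl]-3-methyl-8-methylidene-1,3a,4,5,6,7,8,8a-octahydroazulene-4,7-diol
Product: 28 (3aS,4R,5S,7R,8aR)-5-[(2S,3S)-3-(acetyloxy)-6-methylhept-5-en-2-yl]-4-hydroxy-3-methyl-8-methylidene-1,3a,4,5,6,7,8,8a-octahydroazulen-7-yl acetate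
Conditions: Ac2O (2.3 equiv), pyridine, DMAP (5 mol%), CH2Cl2, −20 to 0 °C, monitored
Reagents that add atoms: acetic anhydride, CC(=O)OC(C)=O
Why: Nucleophile-catalysed acylation should discriminate by hindrance, so that the allylic C7–OH and the side-chain C3'–OH are acetylated while the C4–OH, flanked by the two methines C3a and C5, stays free.

**Compound list**

1 | cyclopent-2-en-1-one | O=C1C=CCC1 | starting material
2 | ethynyl(trimethyl)silane | C#C[Si](C)(C)C | starting material
3 | bis(2-methylpropyl)[1-(trimethylsilyl)ethenyl]alumane | C=C([Si](C)(C)C)[Al](CC(C)C)CC(C)C | intermediate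
4 | bis(2-methylpropyl)({(3R)-3-[1-(trimethylsilyl)ethenyl]cyclopent-1-en-1-yl}oxy)alumane | CC(C)C[Al](CC(C)C)OC1=C[C@@H](CC1)C(=C)[Si](C)(C)C | intermediate
5 | trimethyl({(3R)-3-[1-(trimethylsilyl)ethenyl]cyclopent-1-en-1-yl}oxy)silane | C[Si](C)(C)OC1=C[C@@H](CC1)C(=C)[Si](C)(C)C | intermediate
6 | (2R,3R)-2-(hydroxymethyl)-3-[1-(trimethylsilyl)ethenyl]cyclopentan-1-one | OC[C@@H]1C(=O)CC[C@H]1C(=C)[Si](C)(C)C | intermediate
7 | (2R,3R)-2-({[tert-butyl(dimethyl)silyl]oxy}methyl)-3-[1-(trimethylsilyl)ethenyl]cyclopentan-1-one | CC(C)(C)[Si](C)(C)OC[C@@H]1C(=O)CC[C@H]1C(=C)[Si](C)(C)C | intermediate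
8 | lithium (4R,5R)-5-({[tert-butyl(dimethyl)silyl]oxy}methyl)-4-[1-(trimethylsilyl)ethenyl]cyclopent-1-en-1-olate | CC(C)(C)[Si](C)(C)OC[C@@H]1C(O[Li])=CC[C@H]1C(=C)[Si](C)(C)C | intermediate
9 | (4R,5R)-5-({[tert-butyl(dimethyl)silyl]oxy}methyl)-4-[1-(trimethylsilyl)ethenyl]cyclopent-1-en-1-yl trifluoromethanesulfonate | CC(C)(C)[Si](C)(C)OC[C@@H]1C(OS(=O)(=O)C(F)(F)F)=CC[C@H]1C(=C)[Si](C)(C)C | intermediate
10 | tert-butyl(dimethyl)({(1S,5R)-2-methyl-5-[1-(trimethylsilyl)ethenyl]cyclopent-2-en-1-yl}methoxy)silane | CC(C)(C)[Si](C)(C)OC[C@@H]1C(C)=CC[C@H]1C(=C)[Si](C)(C)C | intermediate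
11 | tert-butyl({(1S,5R)-5-(1-iodoethenyl)-2-methylcyclopent-2-en-1-yl}methoxy)dimethylsilane | CC(C)(C)[Si](C)(C)OC[C@@H]1C(C)=CC[C@H]1C(I)=C | intermediate
12 | [(1S,5R)-5-(1-iodoethenyl)-2-methylcyclopent-2-en-1-yl]methanol | OC[C@@H]1C(C)=CC[C@H]1C(I)=C | intermediate
13 | (1S,5R)-5-(1-iodoethenyl)-2-methylcyclopent-2-ene-1-carbaldehyde | O=C[C@@H]1C(C)=CC[C@H]1C(I)=C | intermediate
14 | 4-methylpent-3-en-1-ol | CC(C)=CCCO | starting material
15 | 4-methylpent-3-enal | CC(C)=CCC=O | intermediate
16 | (3Z)-penta-1,3-diene | C=C/C=C\C | starting material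
17 | bis(pinacolato)diboron | CC1(C)OB(OC1(C)C)B1OC(C)(C)C(C)(C)O1 | starting material
18 | 2,2'-[(2S,3Z)-pent-3-ene-1,2-diyl]bis(4,4,5,5-tetramethyl-1,3,2-dioxaborolane) | C/C=C\[C@@H](B1OC(C)(C)C(C)(C)O1)CB1OC(C)(C)C(C)(C)O1 | intermediate
19 | 2-{(2E,4S,5S)-4,8-dimethyl-5-[(4,4,5,5-tetramethyl-1,3,2-dioxaborolan-2-yl)oxy]nona-2,7-dien-1-yl}-4,4,5,5-tetramethyl-1,3,2-dioxaborolane | CC1(C)OB(C/C=C/[C@H](C)[C@H](CC=C(C)C)OB2OC(C)(C)C(C)(C)O2)OC1(C)C | intermediate
20 | O,O'-bis(4,4,5,5-tetramethyl-1,3,2-dioxaborolan-2-yl) derivative (bis-borate) of diol 21 | C=C[C@@H]([C@H](C)[C@H](CC=C(C)C)OB1OC(C)(C)C(C)(C)O1)[C@@H](OB1OC(C)(C)C(C)(C)O1)[C@@H]1C(C)=CC[C@H]1C(I)=C | intermediate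
21 | (1R,2S,3S,4S)-2-ethenyl-1-[(1S,5R)-5-(1-iodoethenyl)-2-methylcyclopent-2-en-1-yl]-3,7-dimethyloct-6-ene-1,4-diol | C=C[C@@H]([C@H](C)[C@H](CC=C(C)C)O)[C@@H](O)[C@@H]1C(C)=CC[C@H]1C(I)=C | intermediate
22 | 1,4-bis(triethylsilyl) ether of 21 | C=C[C@@H]([C@H](C)[C@H](CC=C(C)C)O[Si](CC)(CC)CC)[C@@H](O[Si](CC)(CC)CC)[C@@H]1C(C)=CC[C@H]1C(I)=C | intermediate
23 | B-alkyl-9-borabicyclo[3.3.1]nonane from 22 (boron on the former terminal vinyl carbon) | C1CCC2CCCC1B2CC[C@@H]([C@H](C)[C@H](CC=C(C)C)O[Si](CC)(CC)CC)[C@@H](O[Si](CC)(CC)CC)[C@@H]1C(C)=CC[C@H]1C(I)=C | intermediate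
24 | (3S,4S,5S)-3-{(R)-[(1S,5R)-5-(1-iodoethenyl)-2-methylcyclopent-2-en-1-yl][(triethylsilyl)oxy]methyl}-4,8-dimethyl-5-[(triethylsilyl)oxy]non-7-en-1-ol | OCC[C@@H]([C@H](C)[C@H](CC=C(C)C)O[Si](CC)(CC)CC)[C@@H](O[Si](CC)(CC)CC)[C@@H]1C(C)=CC[C@H]1C(I)=C | intermediate
25 | (3S,4S,5S)-3-{(R)-[(1S,5R)-5-(1-iodoethenyl)-2-methylcyclopent-2-en-1-yl][(triethylsilyl)oxy]methyl}-4,8-dimethyl-5-[(triethylsilyl)oxy]non-7-enal | O=CC[C@@H]([C@H](C)[C@H](CC=C(C)C)O[Si](CC)(CC)CC)[C@@H](O[Si](CC)(CC)CC)[C@@H]1C(C)=CC[C@H]1C(I)=C | intermediate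
26 | (3aS,4R,5S,7R,8aR)-3-methyl-8-methylidene-5-{(2S,3S)-6-methyl-3-[(triethylsilyl)oxy]hept-5-en-2-yl}-4-[(triethylsilyl)oxy]-1,3a,4,5,6,7,8,8a-octahydroazulen-7-ol | C=C1[C@H](O)C[C@@H]([C@H](C)[C@H](CC=C(C)C)O[Si](CC)(CC)CC)[C@@H](O[Si](CC)(CC)CC)[C@@H]2C(C)=CC[C@@H]12 | intermediate
27 | (3aS,4R,5S,7R,8aR)-5-[(2S,3S)-3-hydroxy-6-methylhept-5-en-2-yl]-3-methyl-8-methylidene-1,3a,4,5,6,7,8,8a-octahydroazulene-4,7-diol | C=C1[C@H](O)C[C@@H]([C@H](C)[C@H](CC=C(C)C)O)[C@@H](O)[C@@H]2C(C)=CC[C@@H]12 | intermediate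
28 | (3aS,4R,5S,7R,8aR)-5-[(2S,3S)-3-(acetyloxy)-6-methylhept-5-en-2-yl]-4-hydroxy-3-methyl-8-methylidene-1,3a,4,5,6,7,8,8a-octahydroazulen-7-yl acetate | C=C1[C@H](OC(C)=O)C[C@@H]([C@H](C)[C@H](CC=C(C)C)OC(C)=O)[C@@H](O)[C@@H]2C(C)=CC[C@@H]12 | target

**Step count**

Total step count: 16. Longest linear sequence: 15 steps (steps 1–8 and 10–16); step 9 is a one-step side branch.

**Three steps most likely to fail**

Step 10. The second, intermolecular allylboration may lose facial selectivity if catalyst control is opposed by the α-stereocentre of 13. The hindered γ-branched allylboronate may also add so slowly that 13 enolises into conjugation. The fallback sets out from 19 and forms the C4–C5 bond with an allylchromium reagent instead. Aldehyde 13 is withheld and 19 is worked up oxidatively (NaOH, H2O2) to (2E,4S,5S)-4,8-dimethylnona-2,7-diene-1,5-diol F1. The primary allylic hydroxyl is exchanged selectively with NBS/Me2S to give (2E,4S,5S)-1-bromo-4,8-dimethylnona-2,7-dien-5-ol F2. F2 and 13 are then joined with CrCl2 in THF (Nozaki–Hiyama allylation, anti-selective through the chair of the γ-substituted allylchromium, with a chiral ligand on chromium if needed to steer the aldehyde face). This should give 21, where the route is rejoined at step 11.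

Step 14. Closure of the seven-membered ring may be slow enough for protodeiodination to compete, and the ligand may not fully control which face of the aldehyde is attacked, giving C7 epimers. The fallback sets out from 26 as obtained (epimer mixture at C7) and sets C7 by ketone reduction instead of C–C bond formation. Dess–Martin oxidation gives the C7 ketone (exocyclic enone) of 26 F3. Corey–Bakshi–Shibata reduction with the (S)-oxazaborolidine and catecholborane (1,2-reduction, the alkenyl side acting as the large group) should return 26 as the (7R) alcohol.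

Step 16. The rate difference between the three secondary hydroxyls may be too small, leading to acylation at C4 or incomplete acylation at the branched C3' carbinol. The fallback sets out from 26 and unveils the hydroxyls one after the other. Acetylation (Ac2O, DMAP) gives the C7 acetate of 26 F4. Methanolysis with PPTS in MeOH at 0 °C should remove the less hindered C3' silyl ether first, giving the C3' alcohol F5. A second acetylation gives the 7,3'-diacetate 4-triethylsilyl ether F6, and HF·pyridine then frees the C4–OH and comes back to the route at 28.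

**Further compounds**

F1 | step 10 | (2E,4S,5S)-4,8-dimethylnona-2,7-diene-1,5-diol | OC/C=C/[C@H](C)[C@H](CC=C(C)C)O
F2 | step 10 | (2E,4S,5S)-1-bromo-4,8-dimethylnona-2,7-dien-5-ol | BrC/C=C/[C@H](C)[C@H](CC=C(C)C)O
F3 | step 14 | (3aS,4R,5S,8aR)-3-methyl-8-methylidene-5-{(2S,3S)-6-methyl-3-[(triethylsilyl)oxy]hept-5-en-2-yl}-4-[(triethylsilyl)oxy]-octahydroazulen-7-one (C7 ketone of 26) | C=C1C(=O)C[C@@H]([C@H](C)[C@H](CC=C(C)C)O[Si](CC)(CC)CC)[C@@H](O[Si](CC)(CC)CC)[C@@H]2C(C)=CC[C@@H]12
F4 | step 16 | C7 acetate of 26 | C=C1[C@H](OC(C)=O)C[C@@H]([C@H](C)[C@H](CC=C(C)C)O[Si](CC)(CC)CC)[C@@H](O[Si](CC)(CC)CC)[C@@H]2C(C)=CC[C@@H]12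
F5 | step 16 | C7 acetate with free C3'–OH and C4 triethylsilyl ether | C=C1[C@H](OC(C)=O)C[C@@H]([C@H](C)[C@H](CC=C(C)C)O)[C@@H](O[Si](CC)(CC)CC)[C@@H]2C(C)=CC[C@@H]12
F6 | step 16 | 4-O-triethylsilyl ether of 28 | C=C1[C@H](OC(C)=O)C[C@@H]([C@H](C)[C@H](CC=C(C)C)OC(C)=O)[C@@H](O[Si](CC)(CC)CC)[C@@H]2C(C)=CC[C@@H]12
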